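The route rests on disconnecting the C1–C14 bond of the cyclohexane (ring A), read as the β-oxygenated carbonyl unit C14(O)–C1(CH3)–C2. A SmI2-mediated intramolecular Reformatsky aldol of an open-chain α-bromo ester aldehyde closes ring A and sets quaternary C1 and carbinol C14 in one operation. The step is stereoconvergent: both C1 epimers of the bromide, formed by an unselective Johnson–Claisen/bromination sequence, collapse to one samarium enolate. The precursor carries only the C10–C12 stereotriad. Afterwards the ester and a propenyl group are grown into the two side chains, the lactone is annulated by a chelation-controlled aldol, and the ten-membered ring is closed by metathesis before the final epoxidation.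

Key step: step 8

Remark: briarane numbering is used throughout (ring A = C1, C10–C14; ten-membered ring = C1–C10; lactone = C7, C8, C17, C19); β is the face of ring A that carries the C1 methyl group; the two B(Ipc)2 reagents are taken as preformed from commercial (+)-Ipc2BOMe, and 33 as commercial.

Step 1
Reactants: 1 3-[(tert-butyldimethylsilyl)oxy]propanal
Product: 2 (3S,4R)-1-[(tert-butyldimethylsilyl)oxy]-4-methylhex-5-en-3-ol
Conditions: preformed (E)-crotyl-B(Ipc)2 (Ipc from (−)-α-pinene), THF, −78 °C; then NaOH, H2O2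
Reagents that add atoms: (E)-but-2-en-1-yldiisopinocampheylborane, C/C=C/CB([C@H]1C[C@H]2C[C@H](C2(C)C)[C@@H]1C)[C@H]1C[C@H]2C[C@H](C2(C)C)[C@@H]1C
Why: Brown crotylboration through a closed chair transition state, in which the (E)-crotyl unit gives the anti relation of the C11 methyl and C12 hydroxyl groups and the Ipc groups direct attack to the Re face of the aldehyde, which should set C11 and C12.

Step 2
Reactants: 2 (3S,4R)-1-[(tert-butyldimethylsilyl)oxy]-4-methylhex-5-en-3-ol
Product: 3 (3R,4S)-4,6-bis[(tert-butyldimethylsilyl)oxy]-3-methylhex-1-ene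
Conditions: tBuMe2SiCl, imidazole, DMF, rt
Reagents that add atoms: tert-butyldimethylsilyl chloride, CC(C)(C)[Si](C)(C)Cl
Why: Standard silylation of the secondary alcohol, which touches no stereocenter and gives a C12 ether that survives to step 30.

Step 3
Reactants: 3 (3R,4S)-4,6-bis[(tert-butyldimethylsilyl)oxy]-3-methylhex-1-ene; 4 (S)-but-3-en-2-ol
Product: 5 (2S,3E,5R,6S)-6,8-bis[(tert-butyldimethylsilyl)oxy]-5-methyloct-3-en-2-ol
Conditions: second-generation Hoveyda–Grubbs catalyst (5 mol %), CH2Cl2, 40 °C, excess 4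
Reagents that add atoms: none
Why: Olefin cross-metathesis of the terminal alkene with the secondary allylic alcohol should give the E-disubstituted alkene, and the C8 carbinol center comes unchanged from enantiopure 4.

Step 4
Reactants: 5 (2S,3E,5R,6S)-6,8-bis[(tert-butyldimethylsilyl)oxy]-5-methyloct-3-en-2-ol; 6 triethyl orthopropionate
Product: 8 ethyl (2RS,3S,4R,5S)-5,7-bis[(tert-butyldimethylsilyl)oxy]-2,4-dimethyl-3-[(E)-prop-1-enyl]heptanoate, via ketene acetal 7 (not isolated)
Conditions: EtCO2H (cat.), xylene, 140 °C, EtOH distilled off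
Reagents that add atoms: none
Why: Johnson–Claisen rearrangement through a chair transition state with the C8 methyl group equatorial transfers the (S)-carbinol chirality to C10 while forming the C1–C10 bond and the E-propenyl group; C1 forms as a mixture, which is harmless.

Step 5
Reactants: 8 ethyl (2RS,3S,4R,5S)-5,7-bis[(tert-butyldimethylsilyl)oxy]-2,4-dimethyl-3-[(E)-prop-1-enyl]heptanoate
Product: 10 ethyl (2RS,3S,4R,5S)-2-bromo-5,7-bis[(tert-butyldimethylsilyl)oxy]-2,4-dimethyl-3-[(E)-prop-1-enyl]heptanoate, via lithium enolate 9 (not isolated)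
Conditions: LiN(iPr)2, THF, −78 °C; then CBr4
Reagents that add atoms: carbon tetrabromide, BrC(Br)(Br)Br
Why: Electrophilic bromination of the ester enolate gives the tertiary α-bromo ester as both C1 epimers, which converge in step 8.

Step 6
Reactants: 10 ethyl (2RS,3S,4R,5S)-2-bromo-5,7-bis[(tert-butyldimethylsilyl)oxy]-2,4-dimethyl-3-[(E)-prop-1-enyl]heptanoate
Product: 11 ethyl (2RS,3S,4R,5S)-2-bromo-5-[(tert-butyldimethylsilyl)oxy]-7-hydroxy-2,4-dimethyl-3-[(E)-prop-1-enyl]heptanoate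
Conditions: camphorsulfonic acid (cat.), MeOH/CH2Cl2, 0 °C
Reagents that add atoms: none
Why: Acid methanolysis should cleave the primary silyl ether much faster than the hindered secondary one (selective desilylation).

Step 7
Reactants: 11 ethyl (2RS,3S,4R,5S)-2-bromo-5-[(tert-butyldimethylsilyl)oxy]-7-hydroxy-2,4-dimethyl-3-[(E)-prop-1-enyl]heptanoate
Product: 12 ethyl (2RS,3S,4R,5S)-2-bromo-5-[(tert-butyldimethylsilyl)oxy]-2,4-dimethyl-7-oxo-3-[(E)-prop-1-enyl]heptanoate
Conditions: Dess–Martin periodinane, NaHCO3, CH2Cl2, 0 °C → rt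
Reagents that add atoms: none
Why: Dess–Martin oxidation gives the C14 aldehyde under buffered, non-basic conditions that spare the tertiary bromide.

Step 8
Reactants: 12 ethyl (2RS,3S,4R,5S)-2-bromo-5-[(tert-butyldimethylsilyl)oxy]-2,4-dimethyl-7-oxo-3-[(E)-prop-1-enyl]heptanoate
Product: 14 ethyl (1R,2S,3R,4S,6S)-4-[(tert-butyldimethylsilyl)oxy]-6-hydroxy-1,3-dimethyl-2-[(E)-prop-1-enyl]cyclohexane-1-carboxylate, via samarium enolate 13 (not isolated)
Conditions: SmI2 (2.2 equiv), THF, −78 °C; then aq. NH4Cl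
Reagents that add atoms: none
Why: Two electrons from divalent samarium cleave the C–Br bond of either C1 epimer of 12 to the same trivalent samarium ester enolate 13, which adds to the tethered aldehyde; the closest known reaction type is the SmI2-promoted intramolecular Reformatsky (aldol) cyclization. Ring A closes in a 6-(enolexo)-exo-trig mode through a chair transition state with the C10 propenyl and C12 silyloxy groups equatorial. C1 is controlled by A(1,3) strain: the C10–H bond eclipses the enolate plane, the tether through C11 delivers the aldehyde to one enolate face, and the C1 methyl group should therefore end cis to the C10 substituent. C14 is controlled by the samarium chelate between enolate oxygen and aldehyde oxygen, which should place the new hydroxyl axial and cis to the ester. The step needs reduction of the tertiary bromide in preference to the aldehyde, secured by the easy reduction of the α-bromo ester at −78 °C.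

Step 9
Reactants: 14 ethyl (1R,2S,3R,4S,6S)-4-[(tert-butyldimethylsilyl)oxy]-6-hydroxy-1,3-dimethyl-2-[(E)-prop-1-enyl]cyclohexane-1-carboxylate
Product: 15 ethyl (1R,2S,3R,4S,6S)-4-[(tert-butyldimethylsilyl)oxy]-6-(methoxymethoxy)-1,3-dimethyl-2-[(E)-prop-1-enyl]cyclohexane-1-carboxylate
Conditions: MeOCH2Cl, iPr2NEt, Bu4NI (cat.), CH2Cl2, 0 → 40 °C
Reagents that add atoms: chloromethyl methyl ether, COCCl
Why: Alkylation of the hindered C14 alcohol with an amine base avoids retro-aldol cleavage and installs the chelating ether used in step 19.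

Step 10
Reactants: 15 ethyl (1R,2S,3R,4S,6S)-4-[(tert-butyldimethylsilyl)oxy]-6-(methoxymethoxy)-1,3-dimethyl-2-[(E)-prop-1-enyl]cyclohexane-1-carboxylate
Product: 17 ring A C9 aldehyde (10β-formyl), via ozonide 16 (not isolated)
Conditions: O3, CH2Cl2, −78 °C; then PPh3
Reagents that add atoms: ozone, [O-][O+]=O
Why: Ozonolysis with reductive work-up cleaves the only alkene to the C9 aldehyde, which is used at once to avoid epimerization at C10.

Step 11
Reactants: 17 ring A C9 aldehyde
Product: 18 C9 allylic alcohols (both C9 epimers)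
Conditions: CH2=CHMgBr, THF, −78 °C
Reagents that add atoms: vinylmagnesium bromide, C=C[Mg]Br
Why: Grignard 1,2-addition to the aldehyde at low temperature leaves the neopentyl ester alone; the C9 configuration is of no concern because it is reset in steps 12 and 13.

Step 12
Reactants: 18 C9 allylic alcohols
Product: 19 ring A vinyl ketone (C9 ketone)
Conditions: Dess–Martin periodinane, NaHCO3, CH2Cl2, 0 °C
Reagents that add atoms: none
Why: Dess–Martin oxidation converts both epimeric allylic alcohols into one enone.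

Step 13
Reactants: 19 ring A vinyl ketone
Product: 20 C9 allylic alcohol with O9 configured as in the target
Conditions: NaBH4, CeCl3·7H2O, MeOH, −78 °C
Reagents that add atoms: none
Why: Luche 1,2-reduction under Felkin–Anh control, with hydride attacking anti to quaternary C1 of the C10 stereocenter, should set C9.

Step 14
Reactants: 20 C9 allylic alcohol
Product: 21 9-O-methoxymethyl ether of 20
Conditions: MeOCH2Cl, iPr2NEt, Bu4NI (cat.), CH2Cl2, rt
Reagents that add atoms: chloromethyl methyl ether, COCCl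
Why: Acetal ether formation protects O9 with a group that can chelate in step 25 and that survives until step 28.

Step 15
Reactants: 21 9-O-methoxymethyl ether
Product: 23 C8 aldehyde (α-methoxymethoxy aldehyde), via ozonide 22 (not isolated)
Conditions: O3, CH2Cl2, −78 °C; then PPh3
Reagents that add atoms: ozone, [O-][O+]=O
Why: Ozonolysis of the only alkene gives the α-alkoxy aldehyde without touching the C9 stereocenter.

Step 16
Reactants: 23 C8 aldehyde
Product: 24 alkoxyallylation product (C8 alcohol, C7 4-methoxyphenyl ether, vinyl group; 7,8-syn, 8,9-anti)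
Conditions: preformed (Z)-[3-(4-methoxyphenoxy)allyl]-B(Ipc)2 (Ipc from (−)-α-pinene), THF, −78 °C; then NaOH, H2O2
Reagents that add atoms: (Z)-[3-(4-methoxyphenoxy)prop-2-en-1-yl]diisopinocampheylborane, COc1ccc(O/C=C\CB([C@H]2C[C@H]3C[C@H](C3(C)C)[C@@H]2C)[C@H]2C[C@H]3C[C@H](C3(C)C)[C@@H]2C)cc1
Why: Brown alkoxyallylboration through a closed chair transition state, in which the Z reagent gives the 7,8-syn adduct and the Ipc groups direct attack to the Re face of the aldehyde (matched with the Felkin preference of the α-alkoxy aldehyde), should set C7; C8 is oxidized later.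

Step 17
Reactants: 24 alkoxyallylation product
Product: 25 8-O-triethylsilyl ether of 24
Conditions: Et3SiCl, imidazole, DMF, 0 °C
Reagents that add atoms: chlorotriethylsilane, CC[Si](Cl)(CC)CC
Why: Silylation masks the C8 alcohol while the C1 side chain is built.

Step 18
Reactants: 25 8-O-triethylsilyl ether
Product: 26 C2 aldehyde (CHO on C1)
Conditions: iBu2AlH (1.1 equiv), toluene, −78 °C
Reagents that add atoms: none
Why: Partial reduction of the hindered ester should stop at the aldehyde because the tetrahedral aluminate is held by chelation to the C14 ether until work-up.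

Step 19
Reactants: 26 C2 aldehyde
Product: 27 C2 allylic alcohol (C2 configured as in the target)
Conditions: MgBr2·OEt2, then CH2=CHMgBr, CH2Cl2, −78 °C
Reagents that add atoms: vinylmagnesium bromide, C=C[Mg]Br
Why: Cram-chelate addition, in which magnesium bridges the aldehyde oxygen and the C14 ether and vinyl attacks from the face of the C1 methyl group, anti to C10 and its side chain, should set C2.

Step 20
Reactants: 27 C2 allylic alcohol
Product: 28 erythro 3,4-epoxy-2-ol
Conditions: Ti(OiPr)4, D-(−)-diisopropyl tartrate, tBuOOH, 4 Å molecular sieves, CH2Cl2, −20 °C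
Reagents that add atoms: tert-butyl hydroperoxide, CC(C)(C)OO
Why: Sharpless asymmetric epoxidation in the matched sense for this carbinol should give the erythro epoxy alcohol and so set C3, and only the free allylic alcohol reacts.

Step 21
Reactants: 28 erythro 3,4-epoxy-2-ol
Product: 29 erythro 2,3-diol with the C4–C5 isopropenyl unit
Conditions: CH2=C(CH3)MgBr, CuI (10 mol %), THF, −40 → 0 °C
Reagents that add atoms: isopropenylmagnesium bromide, CC(=C)[Mg]Br
Why: Copper-catalyzed Grignard opening of the terminal epoxide at unhindered C4 leaves C3 untouched and brings in C5 with its methyl group and the metathesis handle.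

Step 22
Reactants: 29 erythro 2,3-diol
Product: 30 2,3-diacetate
Conditions: Ac2O, pyridine, DMAP (cat.), CH2Cl2, rt
Reagents that add atoms: acetic anhydride, CC(=O)OC(C)=O
Why: Acylation installs the two final acetates, which also serve as protecting groups for the rest of the route.

Step 23
Reactants: 30 2,3-diacetate
Product: 31 C8 alcohol
Conditions: HF·pyridine, pyridine, THF, 0 °C
Reagents that add atoms: none
Why: Buffered fluoride should cleave the triethylsilyl ether and leave the bulkier silyl ether, the acetal ethers and the acetates.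

Step 24
Reactants: 31 C8 alcohol
Product: 32 C8 ketone
Conditions: Dess–Martin periodinane, NaHCO3, CH2Cl2, 0 °C
Reagents that add atoms: none
Why: Dess–Martin oxidation gives the α,α'-dioxygenated ketone under neutral conditions that should not isomerize the C7 vinyl group.

Step 25
Reactants: 32 C8 ketone; 33 (2S,5S)-2-tert-butyl-5-methyl-1,3-dioxolan-4-one
Product: 35 aldol adduct (C8 tertiary alcohol bearing the dioxolanone as C17), via lithium enolate 34 (not isolated)
Conditions: 33, LiN(iPr)2, THF, −78 °C; CeCl3; then 32, −78 °C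
Reagents that add atoms: none
Why: Aldol addition of the Seebach lactate enolate (self-regeneration of stereocenters), in which the ketone face is set by Cram chelation to the C9 acetal ether (the aryl ether at C7 does not chelate) and the enolate reacts anti to its tert-butyl group, should set C8 and C17, while the cerium enolate suppresses enolization.

Step 26
Reactants: 35 aldol adduct
Product: 37 lactone diene, via hydroxy dioxolanone 36 (not isolated)
Conditions: (NH4)2Ce(NO3)6, MeCN/H2O, 0 °C; then camphorsulfonic acid (cat.), CH2Cl2, rt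
Reagents that add atoms: none
Why: Oxidative removal of the 4-methoxyphenyl ether frees the C7 hydroxyl, which lactonizes onto the activated acetal ester with loss of pivalaldehyde, while protected O9 cannot compete.

Step 27
Reactants: 37 lactone diene
Product: 38 ten-membered (5Z)-alkene
Conditions: second-generation Hoveyda–Grubbs catalyst (10 mol %), toluene (1 mM), 80 °C
Reagents that add atoms: none
Why: Ring-closing metathesis of the isopropenyl and vinyl groups at high dilution, with the chain pre-organized by ring A and the lactone, should close the ten-membered ring, and ring strain should favour the Z-trisubstituted alkene.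

Step 28
Reactants: 38 ten-membered (5Z)-alkene
Product: 39 9,14-diol
Conditions: ZnBr2, n-PrSH, CH2Cl2, 0 °C
Reagents that add atoms: none
Why: Lewis acid and thiol cleave both methoxymethyl ethers (acetal exchange) under conditions that should spare the acetates, lactone, alkene and silyl ether.

Step 29
Reactants: 39 9,14-diol
Product: 40 2,3,9,14-tetraacetate
Conditions: Ac2O, pyridine, DMAP (cat.), CH2Cl2, rt
Reagents that add atoms: acetic anhydride, CC(=O)OC(C)=O
Why: Acylation of the two secondary alcohols, in which the tertiary C8 and C17 hydroxyls are too hindered to react.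

Step 30
Reactants: 40 2,3,9,14-tetraacetate
Product: 41 5,6-deoxy target (free C12 alcohol)
Conditions: HF·pyridine, pyridine, THF, 0 °C → rt
Reagents that add atoms: none
Why: Fluoride cleavage of the last silyl ether under buffered conditions that leave acetates and lactone intact.

Step 31
Reactants: 41 5,6-deoxy target
Product: 42 CNP0287149.1
Conditions: mCPBA, NaHCO3, CH2Cl2, 0 °C
Reagents that add atoms: 3-chloroperbenzoic acid, OOC(=O)c1cccc(Cl)c1
Why: Prilezhaev epoxidation of the only alkene by peripheral attack anti to C8 (C7–H in the alkene plane, A(1,3) strain) should give the 5,6-epoxide threo to O7, as in the target.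

Compound list
1 | 3-[(tert-butyldimethylsilyl)oxy]propanal | O=CCCO[Si](C)(C)C(C)(C)C | starting material
2 | (3S,4R)-1-[(tert-butyldimethylsilyl)oxy]-4-methylhex-5-en-3-ol | C=C[C@@H](C)[C@@H](O)CCO[Si](C)(C)C(C)(C)C | intermediate
3 | (3R,4S)-4,6-bis[(tert-butyldimethylsilyl)oxy]-3-methylhex-1-ene | C=C[C@@H](C)[C@@H](O[Si](C)(C)C(C)(C)C)CCO[Si](C)(C)C(C)(C)C | intermediate
4 | (S)-but-3-en-2-ol | C[C@H](O)C=C | starting material
5 | (2S,3E,5R,6S)-6,8-bis[(tert-butyldimethylsilyl)oxy]-5-methyloct-3-en-2-ol | C[C@H](O)/C=C/[C@@H](C)[C@@H](O[Si](C)(C)C(C)(C)C)CCO[Si](C)(C)C(C)(C)C | intermediate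
6 | triethyl orthopropionate | CCC(OCC)(OCC)OCC | starting material
7 | mixed ketene acetal: 1-ethoxyprop-1-enyl ether of 5 | CC=C(OCC)O[C@@H](C)/C=C/[C@@H](C)[C@@H](O[Si](C)(C)C(C)(C)C)CCO[Si](C)(C)C(C)(C)C | intermediate
8 | ethyl (2RS,3S,4R,5S)-5,7-bis[(tert-butyldimethylsilyl)oxy]-2,4-dimethyl-3-[(E)-prop-1-enyl]heptanoate | CCOC(=O)C(C)[C@@H](/C=C/C)[C@@H](C)[C@@H](O[Si](C)(C)C(C)(C)C)CCO[Si](C)(C)C(C)(C)C | intermediate
9 | lithium enolate of 8 | CCOC(O[Li])=C(C)[C@@H](/C=C/C)[C@@H](C)[C@@H](O[Si](C)(C)C(C)(C)C)CCO[Si](C)(C)C(C)(C)C | intermediate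
10 | ethyl (2RS,3S,4R,5S)-2-bromo-5,7-bis[(tert-butyldimethylsilyl)oxy]-2,4-dimethyl-3-[(E)-prop-1-enyl]heptanoate | CCOC(=O)C(C)(Br)[C@@H](/C=C/C)[C@@H](C)[C@@H](O[Si](C)(C)C(C)(C)C)CCO[Si](C)(C)C(C)(C)C | intermediate
11 | ethyl (2RS,3S,4R,5S)-2-bromo-5-[(tert-butyldimethylsilyl)oxy]-7-hydroxy-2,4-dimethyl-3-[(E)-prop-1-enyl]heptanoate | CCOC(=O)C(C)(Br)[C@@H](/C=C/C)[C@@H](C)[C@@H](O[Si](C)(C)C(C)(C)C)CCO | intermediate
12 | ethyl (2RS,3S,4R,5S)-2-bromo-5-[(tert-butyldimethylsilyl)oxy]-2,4-dimethyl-7-oxo-3-[(E)-prop-1-enyl]heptanoate | CCOC(=O)C(C)(Br)[C@@H](/C=C/C)[C@@H](C)[C@@H](O[Si](C)(C)C(C)(C)C)CC=O | intermediate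
13 | samarium enolate of 12 (O-bound SmI2 ketene acetal, aldehyde intact) | CCOC(O[Sm](I)I)=C(C)[C@@H](/C=C/C)[C@@H](C)[C@@H](O[Si](C)(C)C(C)(C)C)CC=O | intermediate
14 | ethyl (1R,2S,3R,4S,6S)-4-[(tert-butyldimethylsilyl)oxy]-6-hydroxy-1,3-dimethyl-2-[(E)-prop-1-enyl]cyclohexane-1-carboxylate (ring A: 1β-CH3, 10β-propenyl, 11β-CH3, 12β-OSi, 14α-OH) | CCOC(=O)[C@]1(C)[C@@H](/C=C/C)[C@@H](C)[C@@H](O[Si](C)(C)C(C)(C)C)C[C@@H]1O | intermediate
15 | ethyl (1R,2S,3R,4S,6S)-4-[(tert-butyldimethylsilyl)oxy]-6-(methoxymethoxy)-1,3-dimethyl-2-[(E)-prop-1-enyl]cyclohexane-1-carboxylate | CCOC(=O)[C@]1(C)[C@@H](/C=C/C)[C@@H](C)[C@@H](O[Si](C)(C)C(C)(C)C)C[C@@H]1OCOC | intermediate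
16 | secondary ozonide of 15 (5-methyl-1,2,4-trioxolan-3-yl at C10) | CCOC(=O)[C@]1(C)[C@@H](C2OOC(C)O2)[C@@H](C)[C@@H](O[Si](C)(C)C(C)(C)C)C[C@@H]1OCOC | intermediate
17 | ring A C9 aldehyde: ethyl 10β-formyl-14α-(methoxymethoxy)-1β,11β-dimethyl-12β-[(tert-butyldimethylsilyl)oxy]cyclohexane-1α-carboxylate | CCOC(=O)[C@]1(C)[C@@H](C=O)[C@@H](C)[C@@H](O[Si](C)(C)C(C)(C)C)C[C@@H]1OCOC | intermediate
18 | C9 allylic alcohols: 17 with CH(OH)CH=CH2 at C10 (both C9 epimers) | CCOC(=O)[C@]1(C)[C@@H](C(O)C=C)[C@@H](C)[C@@H](O[Si](C)(C)C(C)(C)C)C[C@@H]1OCOC | intermediate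
19 | ring A vinyl ketone: 17 with C(=O)CH=CH2 at C10 | CCOC(=O)[C@]1(C)[C@@H](C(=O)C=C)[C@@H](C)[C@@H](O[Si](C)(C)C(C)(C)C)C[C@@H]1OCOC | intermediate
20 | C9 allylic alcohol, O9 configured as in the target | CCOC(=O)[C@]1(C)[C@@H]([C@H](O)C=C)[C@@H](C)[C@@H](O[Si](C)(C)C(C)(C)C)C[C@@H]1OCOC | intermediate
21 | 9-O-methoxymethyl ether of 20 | CCOC(=O)[C@]1(C)[C@@H]([C@H](OCOC)C=C)[C@@H](C)[C@@H](O[Si](C)(C)C(C)(C)C)C[C@@H]1OCOC | intermediate
22 | secondary ozonide of 21 (1,2,4-trioxolan-3-yl on C9) | CCOC(=O)[C@]1(C)[C@@H]([C@H](OCOC)C2OOCO2)[C@@H](C)[C@@H](O[Si](C)(C)C(C)(C)C)C[C@@H]1OCOC | intermediate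
23 | C8 aldehyde: ring A with 10β-CH(OCH2OCH3)CHO, C9 as in the target | CCOC(=O)[C@]1(C)[C@@H]([C@H](OCOC)C=O)[C@@H](C)[C@@H](O[Si](C)(C)C(C)(C)C)C[C@@H]1OCOC | intermediate
24 | alkoxyallylation product: side chain C9H(OCH2OCH3)–C8H(OH)–C7H(O-4-methoxyphenyl)–CH=CH2, 8,9-anti and 7,8-syn, C7 and C9 as in the target | CCOC(=O)[C@]1(C)[C@@H]([C@H](OCOC)[C@H](O)[C@@H](Oc2ccc(OC)cc2)C=C)[C@@H](C)[C@@H](O[Si](C)(C)C(C)(C)C)C[C@@H]1OCOC | intermediate
25 | 8-O-triethylsilyl ether of 24 | CCOC(=O)[C@]1(C)[C@@H]([C@H](OCOC)[C@H](O[Si](CC)(CC)CC)[C@@H](Oc2ccc(OC)cc2)C=C)[C@@H](C)[C@@H](O[Si](C)(C)C(C)(C)C)C[C@@H]1OCOC | intermediate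
26 | C2 aldehyde: 25 with CHO in place of CO2Et on C1 | O=C[C@]1(C)[C@@H]([C@H](OCOC)[C@H](O[Si](CC)(CC)CC)[C@@H](Oc2ccc(OC)cc2)C=C)[C@@H](C)[C@@H](O[Si](C)(C)C(C)(C)C)C[C@@H]1OCOC | intermediate
27 | C2 allylic alcohol: C1–CH(OH)–CH=CH2, C2 configured as in the target | C=C[C@H](O)[C@]1(C)[C@@H]([C@H](OCOC)[C@H](O[Si](CC)(CC)CC)[C@@H](Oc2ccc(OC)cc2)C=C)[C@@H](C)[C@@H](O[Si](C)(C)C(C)(C)C)C[C@@H]1OCOC | intermediate
28 | erythro 3,4-epoxy-2-ol: oxirane on C3–C4, C2 and C3 as in the target | C3O[C@@H]3[C@H](O)[C@]1(C)[C@@H]([C@H](OCOC)[C@H](O[Si](CC)(CC)CC)[C@@H](Oc2ccc(OC)cc2)C=C)[C@@H](C)[C@@H](O[Si](C)(C)C(C)(C)C)C[C@@H]1OCOC | intermediate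
29 | erythro 2,3-diol: C1–CH(OH)–CH(OH)–CH2–C(CH3)=CH2 | C=C(C)C[C@H](O)[C@H](O)[C@]1(C)[C@@H]([C@H](OCOC)[C@H](O[Si](CC)(CC)CC)[C@@H](Oc2ccc(OC)cc2)C=C)[C@@H](C)[C@@H](O[Si](C)(C)C(C)(C)C)C[C@@H]1OCOC | intermediate
30 | 2,3-diacetate of 29 | C=C(C)C[C@H](OC(C)=O)[C@H](OC(C)=O)[C@]1(C)[C@@H]([C@H](OCOC)[C@H](O[Si](CC)(CC)CC)[C@@H](Oc2ccc(OC)cc2)C=C)[C@@H](C)[C@@H](O[Si](C)(C)C(C)(C)C)C[C@@H]1OCOC | intermediate
31 | C8 alcohol: 30 without the triethylsilyl group | C=C(C)C[C@H](OC(C)=O)[C@H](OC(C)=O)[C@]1(C)[C@@H]([C@H](OCOC)[C@H](O)[C@@H](Oc2ccc(OC)cc2)C=C)[C@@H](C)[C@@H](O[Si](C)(C)C(C)(C)C)C[C@@H]1OCOC | intermediate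
32 | C8 ketone: side chain C9H(OCH2OCH3)–C(=O)–C7H(O-4-methoxyphenyl)–CH=CH2 | C=C(C)C[C@H](OC(C)=O)[C@H](OC(C)=O)[C@]1(C)[C@@H]([C@H](OCOC)C(=O)[C@@H](Oc2ccc(OC)cc2)C=C)[C@@H](C)[C@@H](O[Si](C)(C)C(C)(C)C)C[C@@H]1OCOC | intermediate
33 | (2S,5S)-2-tert-butyl-5-methyl-1,3-dioxolan-4-one | C[C@@H]1O[C@H](C(C)(C)C)OC1=O | starting material
34 | lithium enolate of 33 | CC1=C(O[Li])O[C@@H](C(C)(C)C)O1 | intermediate
35 | aldol adduct: C8 tertiary alcohol bearing the (2S,5R)-2-tert-butyl-5-methyl-4-oxo-1,3-dioxolan-5-yl group as C17, C8 and C17 as in the target | C=C(C)C[C@H](OC(C)=O)[C@H](OC(C)=O)[C@]1(C)[C@@H]([C@H](OCOC)[C@](O)([C@@H](Oc2ccc(OC)cc2)C=C)[C@@]3(C)O[C@H](C(C)(C)C)OC3=O)[C@@H](C)[C@@H](O[Si](C)(C)C(C)(C)C)C[C@@H]1OCOC | intermediate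
36 | hydroxy dioxolanone: 35 with free C7 hydroxyl | C=C(C)C[C@H](OC(C)=O)[C@H](OC(C)=O)[C@]1(C)[C@@H]([C@H](OCOC)[C@](O)([C@@H](O)C=C)[C@@]3(C)O[C@H](C(C)(C)C)OC3=O)[C@@H](C)[C@@H](O[Si](C)(C)C(C)(C)C)C[C@@H]1OCOC | intermediate
37 | lactone diene: γ-lactone O7–C19(=O)–C17(OH)(CH3)–C8(OH)–C7(vinyl), 8,17-trans-diol | C=C(C)C[C@H](OC(C)=O)[C@H](OC(C)=O)[C@]1(C)[C@@H]([C@H](OCOC)[C@]3(O)[C@H](C=C)OC(=O)[C@]3(C)O)[C@@H](C)[C@@H](O[Si](C)(C)C(C)(C)C)C[C@@H]1OCOC | intermediate
38 | ten-membered (5Z)-alkene: 2,3-diacetate, 9,14-bis(methoxymethyl) ether, 12-silyl ether | CC(=O)O[C@H]1C/C(C)=C\[C@@H]2OC(=O)[C@](C)(O)[C@]2(O)[C@@H](OCOC)[C@H]2[C@@H](C)[C@@H](O[Si](C)(C)C(C)(C)C)C[C@H](OCOC)[C@]2(C)[C@H]1OC(C)=O | intermediate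
39 | 9,14-diol of 38 | CC(=O)O[C@H]1C/C(C)=C\[C@@H]2OC(=O)[C@](C)(O)[C@]2(O)[C@@H](O)[C@H]2[C@@H](C)[C@@H](O[Si](C)(C)C(C)(C)C)C[C@H](O)[C@]2(C)[C@H]1OC(C)=O | intermediate
40 | 2,3,9,14-tetraacetate 12-silyl ether | CC(=O)O[C@H]1C/C(C)=C\[C@@H]2OC(=O)[C@](C)(O)[C@]2(O)[C@@H](OC(C)=O)[C@H]2[C@@H](C)[C@@H](O[Si](C)(C)C(C)(C)C)C[C@H](OC(C)=O)[C@]2(C)[C@H]1OC(C)=O | intermediate
41 | 5,6-deoxy target ((5Z)-alkene, free 8-, 12- and 17-hydroxyls) | CC(=O)O[C@H]1C/C(C)=C\[C@@H]2OC(=O)[C@](C)(O)[C@]2(O)[C@@H](OC(C)=O)[C@H]2[C@@H](C)[C@@H](O)C[C@H](OC(C)=O)[C@]2(C)[C@H]1OC(C)=O | intermediate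
42 | CNP0287149.1 | CC(=O)O[C@H]1C[C@@]2(C)O[C@H]2[C@@H]2OC(=O)[C@](C)(O)[C@]2(O)[C@@H](OC(C)=O)[C@H]2[C@@H](C)[C@@H](O)C[C@H](OC(C)=O)[C@]2(C)[C@H]1OC(C)=O | target

Total step count: 31. Longest linear sequence: 31 steps (from 1 to 42); 4, 6 and 33 enter as commercial partners.

Steps most likely to fail

Step 27. The ten-membered ring may not close: both alkenes are hindered and the lactone stiffens the chain, so intermolecular metathesis (oligomers) or closure to the E-alkene could win. The fallback moves the ring closure ahead of the lactone annulation. It sets out from 35, which is cyclized with the same class of catalyst to the ten-membered dioxolanone F7 while C7 and C8 are still part of a flexible chain. F7 is then treated with (NH4)2Ce(NO3)6 and catalytic acid as in step 26, so that the C7 hydroxyl lactonizes onto the dioxolanone, and the route is rejoined at 38.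

Step 25. Proton transfer from C7 of ketone 32 (enolization, loss of the C7 configuration) or attack of the enolate on the acetates may outrun addition to the hindered carbonyl. The fallback sets out from 32 and builds C17 in the opposite sense, by methyl addition to a ring ketone. The non-basic Reformatsky reagent BrZnCH2CO2Et (Zn, ethyl bromoacetate, THF) adds under the same chelation control to give the β-hydroxy ester F3. (NH4)2Ce(NO3)6 and then catalytic acid remove the aryl ether and close the C17-unsubstituted lactone F4. Its dianion (LiN(SiMe3)2, −78 °C) is hydroxylated with 2-(phenylsulfonyl)-3-phenyloxaziridine to the α-hydroxy lactone F5, and Dess–Martin oxidation gives the α-keto lactone F6. MeMgBr at −78 °C should then add to the C17 ketone from the face of the C8 hydroxyl, anti to C9 and the C7 vinyl group, which gives the 8,17-trans-diol and rejoins the route at 37.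

Step 8. Facial selectivity at the aldehyde carbon may be poor if the chelated transition state does not dominate, which would give a mixture at C14. The fallback sets out from 12. The cyclization is run as before, and the product, 14 together with its C14 epimer F1, is oxidized with Dess–Martin periodinane to the single β-keto ester F2. F2 is reduced with LiBH(sBu)3 (THF, −78 °C), where equatorial attack of the bulky hydride should give the axial C14 alcohol, and the route is rejoined at 14.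

Further compounds
F1 | step 8 | C14 epimer of 14 (14β-hydroxy) | CCOC(=O)[C@]1(C)[C@@H](/C=C/C)[C@@H](C)[C@@H](O[Si](C)(C)C(C)(C)C)C[C@H]1O
F2 | step 8 | ring A β-keto ester (C14 ketone) | CCOC(=O)[C@]1(C)[C@@H](/C=C/C)[C@@H](C)[C@@H](O[Si](C)(C)C(C)(C)C)CC1=O
F3 | step 25 | Reformatsky adduct of 32 (C8 tertiary alcohol with CH2CO2Et as C17–C19) | C=C(C)C[C@H](OC(C)=O)[C@H](OC(C)=O)[C@]1(C)[C@@H]([C@H](OCOC)[C@](O)([C@@H](Oc2ccc(OC)cc2)C=C)CC(=O)OCC)[C@@H](C)[C@@H](O[Si](C)(C)C(C)(C)C)C[C@@H]1OCOC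
F4 | step 25 | lactone with C17H2 (8-hydroxy, 7-vinyl) | C=C(C)C[C@H](OC(C)=O)[C@H](OC(C)=O)[C@]1(C)[C@@H]([C@H](OCOC)[C@]3(O)[C@H](C=C)OC(=O)C3)[C@@H](C)[C@@H](O[Si](C)(C)C(C)(C)C)C[C@@H]1OCOC
F5 | step 25 | α-hydroxy lactone (17-hydroxy, C17 epimers) | C=C(C)C[C@H](OC(C)=O)[C@H](OC(C)=O)[C@]1(C)[C@@H]([C@H](OCOC)[C@]3(O)[C@H](C=C)OC(=O)C3O)[C@@H](C)[C@@H](O[Si](C)(C)C(C)(C)C)C[C@@H]1OCOC
F6 | step 25 | α-keto lactone (C17 ketone) | C=C(C)C[C@H](OC(C)=O)[C@H](OC(C)=O)[C@]1(C)[C@@H]([C@H](OCOC)[C@]3(O)[C@H](C=C)OC(=O)C3=O)[C@@H](C)[C@@H](O[Si](C)(C)C(C)(C)C)C[C@@H]1OCOC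
F7 | step 27 | ten-membered (5Z)-alkene with C7 aryl ether and C17 dioxolanone (ring-closed 35) | CC(=O)O[C@H]1C/C(C)=C\[C@H](Oc3ccc(OC)cc3)[C@](O)([C@@]3(C)O[C@H](C(C)(C)C)OC3=O)[C@@H](OCOC)[C@H]2[C@@H](C)[C@@H](O[Si](C)(C)C(C)(C)C)C[C@H](OCOC)[C@]2(C)[C@H]1OC(C)=O
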